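## Retrosynthetic overview

1. The target is a chain of five rings A–B–C–D–E joined by four CH2 groups. The two outer CH2 links are cut last, between the single free ring CH of rings B and D of a B–C–D trimer and C6 of butanoylfilicinic acid, used as its Mannich salt.
2. The butanoyl groups of rings B and D are removed by a Friedel–Crafts disconnection at an all-ether stage in which both rings are symmetric; ring C carries its butanoyl group from the first step.
3. The strategy rests on rings B and D: each is a benzene ring with oxygen on C2, C4 and C6, and C1, lying between two of these C–O carbons, carries the CH2 to ring C. Each ring is cut back to a 3-ethoxycyclobutenone bound through its C4 to that CH2, plus triisopropylsiloxyacetylene; both rings form in one operation.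
4. The bis-cyclobutenone comes from the ring C bis(propanoyl chloride) by ketene–ethoxyacetylene [2+2] cycloaddition; the two three-carbon arms come from a ring C dibromide by a double Heck reaction.
5. Order of ring formation: ring C is bought as 1,3,5-trimethoxybenzene, then the two four-membered rings, then rings B and D together, and rings A and E are attached preformed.

Key step: step 8

Assumption: the target has no stereocentre and is taken as the enol tautomer of its SMILES; the four-membered-ring CH centres of the bis-cyclobutenone and of the cycloadduct that follows it form as mixtures, are drawn as one diastereomer, and become aromatic carbons in step 8.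

Remark on stoichiometry: the route is two-directional. In steps 3, 6, 8, 10 and 15 two molecules of the second reactant are built into each molecule of the ring C core; the second molecule is entered under "Reagents that add atoms" so that every atom of the product is accounted for.

## Route

Step 1
Reactants: 1 1,3,5-trimethoxybenzene; 2 butanoyl chloride
Product: 3 1-(2,4,6-trimethoxyphenyl)butan-1-one
Conditions: 2 (1.05 equiv), AlCl3 (1.1 equiv), CH2Cl2, 0 °C
Reagents that add atoms: none
Why: Friedel–Crafts acylation of the strongly activated arene should stop after one acyl group because the new ketone deactivates the ring.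

Step 2
Reactants: 3 1-(2,4,6-trimethoxyphenyl)butan-1-one
Product: 4 1-(3,5-dibromo-2,4,6-trimethoxyphenyl)butan-1-one
Conditions: NBS (2.1 equiv), MeCN, 0 °C to rt
Reagents that add atoms: N-bromosuccinimide, O=C1CCC(=O)N1Br
Why: Electrophilic aromatic bromination should take both remaining ring positions, each activated by two ortho and one para methoxy group, while acid-free NBS leaves the ketone α-CH2 alone.

Step 3
Reactants: 4 1-(3,5-dibromo-2,4,6-trimethoxyphenyl)butan-1-one; 5 benzyl acrylate (2.6 equiv; two molecules are incorporated, one per C–Br bond)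
Product: 6 dibenzyl (2E,2'E)-3,3'-(5-butanoyl-2,4,6-trimethoxy-1,3-phenylene)diacrylate
Conditions: 5 (2.6 equiv), Pd2(dba)3 (cat.), P(t-Bu)3 (cat.), Cs2CO3 (2.4 equiv), 1,4-dioxane, 100 °C
Reagents that add atoms: benzyl acrylate (second equivalent of 5), C=CC(=O)OCc1ccccc1
Why: Double Mizoroki–Heck reaction, one acrylate per C–Br bond; the bulky electron-rich phosphine should let zerovalent palladium insert into the di-ortho-substituted C–Br bonds, and syn insertion followed by syn β-hydride elimination gives the E-alkenes.

Step 4
Reactants: 6 dibenzyl (2E,2'E)-3,3'-(5-butanoyl-2,4,6-trimethoxy-1,3-phenylene)diacrylate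
Product: 7 3,3'-(5-butanoyl-2,4,6-trimethoxy-1,3-phenylene)dipropanoic acid
Conditions: H2 (1 atm), 10% Pd/C, EtOAc–EtOH, rt
Reagents that add atoms: none
Why: Catalytic hydrogenation should saturate both alkenes and hydrogenolyse both benzyl esters in one operation, while the hindered electron-rich aryl ketone is not reduced at this pressure.

Step 5
Reactants: 7 3,3'-(5-butanoyl-2,4,6-trimethoxy-1,3-phenylene)dipropanoic acid
Product: 8 3,3'-(5-butanoyl-2,4,6-trimethoxy-1,3-phenylene)dipropanoyl dichloride
Conditions: (COCl)2 (2.5 equiv), DMF (cat.), CH2Cl2, 0 °C to rt; evaporation, used crude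
Reagents that add atoms: oxalyl chloride, ClC(=O)C(Cl)=O
Why: Acid chloride formation through the chloroiminium salt from DMF gives only gaseous by-products and leaves ketone and methyl ethers untouched.

Step 6
Reactants: 8 3,3'-(5-butanoyl-2,4,6-trimethoxy-1,3-phenylene)dipropanoyl dichloride; 9 ethoxyacetylene (6 equiv; two molecules are incorporated, one per ketene)
Product: 11 1-[3,5-bis[(2-ethoxy-4-oxocyclobut-2-en-1-yl)methyl]-2,4,6-trimethoxyphenyl]butan-1-one, via bis-ketene 10 (not isolated)
Conditions: 9 (6 equiv), Et3N (2.4 equiv), Et2O, 0 °C to rt, 8 added slowly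
Reagents that add atoms: ethoxyacetylene (second equivalent of 9), CCOC#C
Why: Dehydrochlorination gives the aldoketene on each arm, and ketene–ynol ether [2+2] cycloaddition joins the nucleophilic CH carbon of one molecule of 9 to each ketene C=O carbon to give the 3-ethoxy-4-alkylcyclobutenone; the ring CH stereocentre of each arm forms without control, which does not matter.

Step 7
Reactants: 12 3-phenylisoxazole; 13 triisopropylsilyl chloride
Product: 16 triisopropylsiloxyacetylene, via 5-lithio-3-phenylisoxazole 14 (not isolated), via lithium ethynolate 15 (not isolated)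
Conditions: n-BuLi (1.0 equiv), THF, −78 to −40 °C; then 13 (1.0 equiv), −78 °C to rt
Reagents that add atoms: none
Why: C5-lithiation of the isoxazole is followed by fragmentation into benzonitrile and the lithium ynolate, and the bulky silyl chloride should silylate the ynolate on oxygen (O-silylation of an ynolate).

Step 8
Reactants: 11 1-[3,5-bis[(2-ethoxy-4-oxocyclobut-2-en-1-yl)methyl]-2,4,6-trimethoxyphenyl]butan-1-one; 16 triisopropylsiloxyacetylene (5 equiv; two molecules are incorporated, one per cyclobutenone)
Product: 19 1-[3,5-bis(2-ethoxy-6-hydroxy-4-triisopropylsilyloxybenzyl)-2,4,6-trimethoxyphenyl]butan-1-one, via bis-vinylketene 17 (not isolated), via bis-vinylcyclobutenone 18 (not isolated)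
Conditions: 16 (5 equiv), toluene (0.05 M), sealed tube, 145 °C
Reagents that add atoms: triisopropylsiloxyacetylene (second equivalent of 16), C#CO[Si](C(C)C)(C(C)C)C(C)C
Why: Proposed new method: each 3-ethoxy-4-alkylcyclobutenone of 11 should open by thermal conrotatory 4π cleavage of its C1–C4 bond, the alkyl group turning outward, to the vinylketene of 17, which adds one molecule of 16 in a [2+2] cycloaddition to the 4-vinyl-3-siloxycyclobutenone of 18, and a second 4π opening, 6π electrocyclisation of the dienylketene and enolisation of the cyclohexadienone then deliver the phenol. The closest known reaction type is the Danheiser benzannulation of cyclobutenones with siloxyalkynes, not yet shown for a 3-alkoxy-4-alkylcyclobutenone or for two such rings in one molecule, although the 4-vinyl-3-siloxycyclobutenone that the known reaction itself passes through is a four-membered ring of the same oxygenation and opens at these temperatures. Rings B and D are each closed by a thermal disrotatory 6π electrocyclisation that joins the former ketene carbon to the carbon carrying the CH2 link, after the cycloaddition has made the two new C–C bonds to the alkyne carbons. No stereocentre is created: the CH centres of the four-membered rings in 11 and 18 all become aromatic carbons. The selectivity the step needs is the orientation of the ketene–alkyne cycloaddition, and the oxygen of 16 secures it by making the CH terminus the nucleophilic carbon that attacks the ketene C=O carbon, so the silyloxy carbon ends para to the CH2 link and the three ring oxygens are mutually meta. Since the cascade needs neither acid nor base, the CH2 links to ring C cannot migrate.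

Step 9
Reactants: 19 1-[3,5-bis(2-ethoxy-6-hydroxy-4-triisopropylsilyloxybenzyl)-2,4,6-trimethoxyphenyl]butan-1-one
Product: 21 1-[2,4,6-trimethoxy-3,5-bis(2,4,6-triethoxybenzyl)phenyl]butan-1-one, via tetraphenol 20 (not isolated)
Conditions: CsF (2.5 equiv), DMF, rt; then Cs2CO3 (6 equiv), EtI (6 equiv), 50 °C
Reagents that add atoms: iodoethane, CCI
Why: Fluoride cleaves the two aryl silyl ethers and Williamson O-ethylation of the four phenoxides makes rings B and D symmetric triethoxybenzyl rings, so the next acylation has only one kind of site.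

Step 10
Reactants: 21 1-[2,4,6-trimethoxy-3,5-bis(2,4,6-triethoxybenzyl)phenyl]butan-1-one; 2 butanoyl chloride (2.4 equiv; two molecules are incorporated, one per outer ring)
Product: 22 1-[3,5-bis(3-butanoyl-2,4,6-triethoxybenzyl)-2,4,6-trimethoxyphenyl]butan-1-one
Conditions: 2 (2.4 equiv), SnCl4 (2.4 equiv), CH2Cl2, −20 to 0 °C
Reagents that add atoms: butanoyl chloride (second equivalent of 2), CCCC(Cl)=O
Why: Friedel–Crafts acylation; ring C has no free position, each triethoxy ring offers two equivalent CH positions, and the first acyl group deactivates its ring so that each ring should take one.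

Step 11
Reactants: 22 1-[3,5-bis(3-butanoyl-2,4,6-triethoxybenzyl)-2,4,6-trimethoxyphenyl]butan-1-one
Product: 23 1-[3,5-bis(3-butanoyl-2,4,6-trihydroxybenzyl)-2,4,6-trihydroxyphenyl]butan-1-one
Conditions: BBr3 (excess), CH2Cl2, −78 °C to rt; then H2O, 0 °C
Reagents that add atoms: none
Why: Lewis-acid cleavage of all nine alkyl aryl ethers, helped by chelation to the ortho ketones; every ring now carries an acyl group, which should disfavour ipso-protonation at the CH2-bearing carbons.

Step 12
Reactants: 24 phloroglucinol; 2 butanoyl chloride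
Product: 25 1-(2,4,6-trihydroxyphenyl)butan-1-one
Conditions: 2 (1.0 equiv), AlCl3 (3 equiv), PhNO2, rt to 60 °C
Reagents that add atoms: none
Why: Friedel–Crafts C-acylation of phloroglucinol should stop at the monoketone because the acyl group deactivates the ring.

Step 13
Reactants: 25 1-(2,4,6-trihydroxyphenyl)butan-1-one
Product: 26 2-butanoyl-3,5-dihydroxy-4,4-dimethylcyclohexa-2,5-dien-1-one (butanoylfilicinic acid)
Conditions: NaOMe (3.2 equiv), MeI (2.2 equiv), MeOH, 0 °C to rt
Reagents that add atoms: iodomethane, CI
Why: Dearomatising C-alkylation; the phloroglucinol polyanion is methylated twice at the same nuclear carbon to give the gem-dimethyl dienone, which is separated from under- and over-methylated material.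

Step 14
Reactants: 26 2-butanoyl-3,5-dihydroxy-4,4-dimethylcyclohexa-2,5-dien-1-one; 27 N,N-dimethylmethyleneiminium iodide (Eschenmoser's salt)
Product: 28 1-(5-butanoyl-2,4-dihydroxy-3,3-dimethyl-6-oxocyclohexa-1,4-dien-1-yl)-N,N-dimethylmethanaminium iodide
Conditions: 27 (1.0 equiv), MeCN, 0 °C to rt, 26 added to 27
Reagents that add atoms: none
Why: Mannich reaction of the preformed iminium salt at C6, the only unsubstituted nucleophilic ring carbon; isolation as the ammonium salt should keep the product from losing amine.

Step 15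
Reactants: 23 1-[3,5-bis(3-butanoyl-2,4,6-trihydroxybenzyl)-2,4,6-trihydroxyphenyl]butan-1-one; 28 Mannich salt of butanoylfilicinic acid (2.4 equiv; two molecules are incorporated, one per outer ring)
Product: 30 CNP0188003.0, via methylene trione 29 (not isolated)
Conditions: 28 (2.4 equiv), NaOAc (2.4 equiv), 1,4-dioxane, 50 °C, N2
Reagents that add atoms: Mannich salt of butanoylfilicinic acid (second equivalent of 28), CCCC(=O)C1=C(O)C(C)(C)C(O)=C(C[NH+](C)C)C1=O.[I-]
Why: Deaminative alkylation; acetate frees the Mannich base, which loses dimethylamine to the 6-methylene trione, and Michael addition of the single free ring CH of rings B and D followed by re-aromatisation should form the two outer CH2 links.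

## Compound list

1 | 1,3,5-trimethoxybenzene | COc1cc(OC)cc(OC)c1 | starting material
2 | butanoyl chloride | CCCC(Cl)=O | starting material
3 | 1-(2,4,6-trimethoxyphenyl)butan-1-one | CCCC(=O)c1c(OC)cc(OC)cc1OC | intermediate
4 | 1-(3,5-dibromo-2,4,6-trimethoxyphenyl)butan-1-one | CCCC(=O)c1c(OC)c(Br)c(OC)c(Br)c1OC | intermediate
5 | benzyl acrylate | C=CC(=O)OCc1ccccc1 | starting material
6 | dibenzyl (2E,2'E)-3,3'-(5-butanoyl-2,4,6-trimethoxy-1,3-phenylene)diacrylate | CCCC(=O)c1c(OC)c(/C=C/C(=O)OCc2ccccc2)c(OC)c(/C=C/C(=O)OCc2ccccc2)c1OC | intermediate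
7 | 3,3'-(5-butanoyl-2,4,6-trimethoxy-1,3-phenylene)dipropanoic acid | CCCC(=O)c1c(OC)c(CCC(=O)O)c(OC)c(CCC(=O)O)c1OC | intermediate
8 | 3,3'-(5-butanoyl-2,4,6-trimethoxy-1,3-phenylene)dipropanoyl dichloride | CCCC(=O)c1c(OC)c(CCC(Cl)=O)c(OC)c(CCC(Cl)=O)c1OC | intermediate
9 | ethoxyacetylene | CCOC#C | starting material
10 | bis-ketene, 1-[2,4,6-trimethoxy-3,5-bis(3-oxoprop-2-en-1-yl)phenyl]butan-1-one | CCCC(=O)c1c(OC)c(CC=C=O)c(OC)c(CC=C=O)c1OC | intermediate
11 | 1-[3,5-bis[(2-ethoxy-4-oxocyclobut-2-en-1-yl)methyl]-2,4,6-trimethoxyphenyl]butan-1-one (one diastereomer drawn; formed as a mixture at the ring CH centres) | CCCC(=O)c1c(OC)c(C[C@H]2C(=O)C=C2OCC)c(OC)c(C[C@H]2C(=O)C=C2OCC)c1OC | intermediate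
12 | 3-phenylisoxazole | c1ccc(-c2ccon2)cc1 | starting material
13 | triisopropylsilyl chloride | CC(C)[Si](Cl)(C(C)C)C(C)C | starting material
14 | 5-lithio-3-phenylisoxazole | [Li]c1cc(-c2ccccc2)no1 | intermediate
15 | lithium ethynolate | [Li]OC#C | intermediate
16 | triisopropylsiloxyacetylene | C#CO[Si](C(C)C)(C(C)C)C(C)C | intermediate
17 | bis-vinylketene, 1-[3,5-bis[(2Z)-3-ethoxy-5-oxopenta-2,4-dien-1-yl]-2,4,6-trimethoxyphenyl]butan-1-one | CCCC(=O)c1c(OC)c(C/C=C(\OCC)C=C=O)c(OC)c(C/C=C(\OCC)C=C=O)c1OC | intermediate
18 | bis-vinylcyclobutenone, each arm (2Z)-3-ethoxy-3-[4-oxo-2-(triisopropylsilyloxy)cyclobut-2-en-1-yl]prop-2-en-1-yl on the ring C core of 11 (one diastereomer drawn; formed as a mixture at the ring CH centres) | CCCC(=O)c1c(OC)c(C/C=C(\OCC)[C@H]2C(=O)C=C2O[Si](C(C)C)(C(C)C)C(C)C)c(OC)c(C/C=C(\OCC)[C@H]2C(=O)C=C2O[Si](C(C)C)(C(C)C)C(C)C)c1OC | intermediate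
19 | 1-[3,5-bis(2-ethoxy-6-hydroxy-4-triisopropylsilyloxybenzyl)-2,4,6-trimethoxyphenyl]butan-1-one | CCCC(=O)c1c(OC)c(Cc2c(O)cc(O[Si](C(C)C)(C(C)C)C(C)C)cc2OCC)c(OC)c(Cc2c(O)cc(O[Si](C(C)C)(C(C)C)C(C)C)cc2OCC)c1OC | intermediate
20 | tetraphenol, 1-[3,5-bis(2-ethoxy-4,6-dihydroxybenzyl)-2,4,6-trimethoxyphenyl]butan-1-one (present as its caesium phenoxide) | CCCC(=O)c1c(OC)c(Cc2c(O)cc(O)cc2OCC)c(OC)c(Cc2c(O)cc(O)cc2OCC)c1OC | intermediate
21 | 1-[2,4,6-trimethoxy-3,5-bis(2,4,6-triethoxybenzyl)phenyl]butan-1-one | CCCC(=O)c1c(OC)c(Cc2c(OCC)cc(OCC)cc2OCC)c(OC)c(Cc2c(OCC)cc(OCC)cc2OCC)c1OC | intermediate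
22 | 1-[3,5-bis(3-butanoyl-2,4,6-triethoxybenzyl)-2,4,6-trimethoxyphenyl]butan-1-one | CCCC(=O)c1c(OC)c(Cc2c(OCC)cc(OCC)c(C(=O)CCC)c2OCC)c(OC)c(Cc2c(OCC)cc(OCC)c(C(=O)CCC)c2OCC)c1OC | intermediate
23 | 1-[3,5-bis(3-butanoyl-2,4,6-trihydroxybenzyl)-2,4,6-trihydroxyphenyl]butan-1-one | CCCC(=O)c1c(O)c(Cc2c(O)cc(O)c(C(=O)CCC)c2O)c(O)c(Cc2c(O)cc(O)c(C(=O)CCC)c2O)c1O | intermediate
24 | phloroglucinol | Oc1cc(O)cc(O)c1 | starting material
25 | 1-(2,4,6-trihydroxyphenyl)butan-1-one | CCCC(=O)c1c(O)cc(O)cc1O | intermediate
26 | 2-butanoyl-3,5-dihydroxy-4,4-dimethylcyclohexa-2,5-dien-1-one (butanoylfilicinic acid) | CCCC(=O)C1=C(O)C(C)(C)C(O)=CC1=O | intermediate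
27 | N,N-dimethylmethyleneiminium iodide (Eschenmoser's salt) | C=[N+](C)C.[I-] | starting material
28 | 1-(5-butanoyl-2,4-dihydroxy-3,3-dimethyl-6-oxocyclohexa-1,4-dien-1-yl)-N,N-dimethylmethanaminium iodide | CCCC(=O)C1=C(O)C(C)(C)C(O)=C(C[NH+](C)C)C1=O.[I-] | intermediate
29 | methylene trione, 2-butanoyl-3-hydroxy-4,4-dimethyl-6-methylenecyclohex-2-ene-1,5-dione | CCCC(=O)C1=C(O)C(C)(C)C(=O)C(=C)C1=O | intermediate
30 | CNP0188003.0 | CCCC(=O)C1=C(O)C(C)(C)C(O)=C(Cc2c(O)c(Cc3c(O)c(Cc4c(O)c(CC5=C(O)C(C)(C)C(O)=C(C(=O)CCC)C5=O)c(O)c(C(=O)CCC)c4O)c(O)c(C(=O)CCC)c3O)c(O)c(C(=O)CCC)c2O)C1=O | target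

## Step count and risks

Total step count: 15. Longest linear sequence: 11 steps (steps 1 to 6, 8 to 11 and 15).

The three steps most likely to fail:

1. Step 8 (Proposed new method). The 3-ethoxy group makes each four-membered ring a vinylogous ester, so the first ring opening may be slow and reversible. At the temperature needed the vinylketene may be lost by inward rotation followed by 1,5-hydrogen shift from the benzylic CH2, by ketene dimerisation, or by acylating phenol already formed, and both arms must react. The fallback uses known chemistry and sets out from 3. Blanc chloromethylation ((CH2O)n, HCl, AcOH) should give 1-[3,5-bis(chloromethyl)-2,4,6-trimethoxyphenyl]butan-1-one F1, a bis-electrophile with no free ring position. Friedel–Crafts benzylation of a large excess of commercial 1,3,5-triethoxybenzene (CCOc1cc(OCC)cc(OCC)c1) with F1 (ZnCl2 cat., CH2Cl2, 0 °C to rt) should give 21, where the route is rejoined before step 10.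

2. Step 7. The unsubstituted ynolate carbon is unhindered, so silylation on carbon to a silylketene may compete with O-silylation, and the ynolate may add to the benzonitrile formed beside it. The fallback does without the siloxyalkyne and sets out from 11. Heating 11 in toluene in a sealed tube with a large excess of ethoxyacetylene 9, fed in portions because it slowly loses ethylene at this temperature, should give 1-[3,5-bis(2,4-diethoxy-6-hydroxybenzyl)-2,4,6-trimethoxyphenyl]butan-1-one F2 by the same benzannulation. O-Ethylation of F2 (EtI, K2CO3, DMF) should give 21, where the route is rejoined.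

3. Step 15. Michael addition and its reverse may equilibrate the methylene bridges, so rings may be redistributed among oligomers; the second capping may also stay incomplete and the end unit may self-condense. The fallback reverses the polarity and sets out from 23. Mannich reaction of 23 with Eschenmoser's salt 27 (2.2 equiv, MeCN, then aqueous NaHCO3) should give 1-[3,5-bis[3-butanoyl-5-(dimethylaminomethyl)-2,4,6-trihydroxybenzyl]-2,4,6-trihydroxyphenyl]butan-1-one F3. Warming F3 with an excess of 26 in 1,4-dioxane should release the o-quinone methide on rings B and D, which the enol carbon C6 of 26 traps to give 30.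

Further compounds
F1 | step 8 | 1-[3,5-bis(chloromethyl)-2,4,6-trimethoxyphenyl]butan-1-one | CCCC(=O)c1c(OC)c(CCl)c(OC)c(CCl)c1OC
F2 | step 7 | 1-[3,5-bis(2,4-diethoxy-6-hydroxybenzyl)-2,4,6-trimethoxyphenyl]butan-1-one | CCCC(=O)c1c(OC)c(Cc2c(O)cc(OCC)cc2OCC)c(OC)c(Cc2c(O)cc(OCC)cc2OCC)c1OC
F3 | step 15 | 1-[3,5-bis[3-butanoyl-5-(dimethylaminomethyl)-2,4,6-trihydroxybenzyl]-2,4,6-trihydroxybenzyl]-2,4,6-trihydroxyphenyl]butan-1-one, that is 1-[3,5-bis[3-butanoyl-5-(dimethylaminomethyl)-2,4,6-trihydroxybenzyl]-2,4,6-trihydroxyphenyl]butan-1-one | CCCC(=O)c1c(O)c(Cc2c(O)c(CN(C)C)c(O)c(C(=O)CCC)c2O)c(O)c(Cc2c(O)c(CN(C)C)c(O)c(C(=O)CCC)c2O)c1O
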